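**Plan**

1. Numbering used throughout (longipinane): C1 = C=O, C2 = CH2, C3 = CHMe, cyclobutane C4–C5–C11–C10, C6 = CMe2, C7–C9 = O‑bearing carbons, C10 = C–Me. The retrosynthesis first removes the three angelates, then the 8,9‑diol (back to a C8=C9 alkene) and the C3 methyl (back to a C2=C3 enone).
2. The central cut is C2–C3 of the six‑membered ring C1–C2–C3–C4–C5–C11. The C1 carbonyl and C3 stand 1,5 across the cyclobutane (C1–C11–C5–C4–C3), so a bicyclo[4.1.1]octene with a C11 acetyl and a C4 formyl group is an aldol donor–acceptor pair; both groups are epimerisable and the seven‑membered bridge holds them syn‑diaxial on the four‑membered ring.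
3. That bicycle is cut at C4–C5 and C10–C11 to an acyclic (Z)‑vinylketene (C4 = ketene carbon) tethered to a 1,3‑diene; its acid precursor is cut at C7–C8 by a vinylogous aldol.
4. Forward: acyclic trienoic acid → ketene [2+2] closes the cyclobutane and the seven‑membered ring together → one‑carbon homologation and Wacker oxidation → aldol condensation closes the six‑membered ring last → cuprate, osmylation, desilylation, threefold esterification.
5. Stereochemistry: C7 comes from the reagent‑controlled vinylogous Mukaiyama aldol and steers the facial sense of the cycloaddition (C4, C5, C10, C11). C3 comes from cuprate attack anti to the C10 bridge, and C8/C9 from osmylation anti to the C7 silyloxy group.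

Key step: step 11

Remark (assumptions): 7 and 14 are E/Z mixtures at the enol‑ether double bond (inconsequential). 15 may be an epimer mixture at C4, which step 11 levels. The promoter antipode in step 5 is the one that delivers the (5R)‑carbinol. In step 15 the order of esterification (C8–OH, then C7–OH, then C9–OH) is assumed from steric accessibility; because the three acyl groups are identical, any other order converges on the same triester.

**Route**

Step 1
Reactants: 1 methyl sorbate
Product: 3 methyl (E)-2,2-dimethylhexa-3,5-dienoate, via methyl 2-methylhexa-3,5-dienoate 2 (not isolated)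
Conditions: LDA (1.1 equiv), THF–HMPA, −78 °C, then MeI; same flask: LDA (1.2 equiv), −78 °C, then MeI, −78 → 0 °C
Reagents that add atoms: iodomethane CI
Why: Deconjugative α‑alkylation of an extended ester enolate: LDA removes the ε‑hydrogen of the sorbate (then the doubly activated α‑hydrogen of 2), the lithium trienolate is methylated at the α‑carbon, and two cycles create the quaternary carbon next to an (E)‑1,3‑diene; no stereocentre is formed.

Step 2
Reactants: 3 methyl (E)-2,2-dimethylhexa-3,5-dienoate
Product: 4 (E)-2,2-dimethylhexa-3,5-dien-1-ol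
Conditions: LiAlH4, Et2O, 0 °C; aqueous NaOH work‑up
Reagents that add atoms: none
Why: Hydride reduction of the ester to the primary alcohol; the unconjugated diene is inert to LiAlH4.

Step 3
Reactants: 4 (E)-2,2-dimethylhexa-3,5-dien-1-ol
Product: 5 (E)-2,2-dimethylhexa-3,5-dienal
Conditions: Dess–Martin periodinane, CH2Cl2, 0 °C → rt
Reagents that add atoms: none
Why: Dess–Martin oxidation gives the aldehyde under neutral conditions; with a quaternary α‑carbon it can neither enolise nor move into conjugation.

Step 4
Reactants: 6 methyl tiglate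
Product: 7 tert-butyl[(1-methoxy-2-methylbuta-1,3-dien-1-yl)oxy]dimethylsilane
Conditions: LDA, THF/DMPU, −78 °C; TBSCl, −78 °C → rt
Reagents that add atoms: tert-butyldimethylsilyl chloride CC(C)(C)[Si](C)(C)Cl
Why: Kinetic γ‑deprotonation of the tiglate and O‑silylation of the lithium dienolate give the silyl dienol ether needed as the vinylogous nucleophile.

Step 5
Reactants: 5 (E)-2,2-dimethylhexa-3,5-dienal; 7 silyl dienol ether
Product: 8 methyl (2E,5R,7E)-5-hydroxy-2,6,6-trimethyldeca-2,7,9-trienoate
Conditions: B‑phenyl oxazaborolidinone from N‑tosyltryptophan (0.5 equiv), i‑PrOH (1.2 equiv), EtCN, −78 °C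
Reagents that add atoms: none
Why: Vinylogous Mukaiyama aldol reaction: the chiral boron Lewis acid activates the non‑enolisable aldehyde and blocks one face, the α‑methyl group and the bulk of the promoter direct bonding to the γ‑carbon of 7, which sets C7 (5R in the chain) under reagent control and gives the (E)‑2‑methylenoate, while isopropanol takes up the silyl group.

Step 6
Reactants: 8 hydroxy ester
Product: 9 methyl (2E,5R,7E)-5-(tert-butyldimethylsilyloxy)-2,6,6-trimethyldeca-2,7,9-trienoate
Conditions: TBSOTf, 2,6‑lutidine, CH2Cl2, −78 → 0 °C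
Reagents that add atoms: tert-butyldimethylsilyl triflate CC(C)(C)[Si](C)(C)OS(=O)(=O)C(F)(F)F
Why: Silylation of the hindered neopentylic alcohol with the reactive silyl triflate; the ether later serves as the steric control element at C7.

Step 7
Reactants: 9 silyl ether ester
Product: 10 (2E,5R,7E)-5-(tert-butyldimethylsilyloxy)-2,6,6-trimethyldeca-2,7,9-trienoic acid
Conditions: LiOH, THF/MeOH/H2O, 40 °C; then 1 M HCl to pH 4
Reagents that add atoms: lithium hydroxide [Li+].[OH-]
Why: Saponification of the methyl ester; the silyl ether and the dienes are stable to aqueous LiOH.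

Step 8
Reactants: 10 trienoic acid
Product: 13 4-(tert-butyldimethylsilyloxy)-1,5,5-trimethyl-8-vinylbicyclo[4.1.1]oct-2-en-7-one, via acid chloride 11 (not isolated), via vinylketene 12 (not isolated)
Conditions: 1‑chloro‑N,N,2‑trimethylprop‑1‑en‑1‑amine (1.2 equiv), CH2Cl2, 0 °C → rt; solvent exchange, then slow addition to Et3N (5 equiv) in toluene at reflux (final ≤ 0.005 M)
Reagents that add atoms: none
Why: Intramolecular vinylketene–alkene [2+2] cycloaddition of the crossed (bridging) type known from dienoyl chlorides: γ‑dehydrohalogenation gives the (Z)‑vinylketene 12, whose electrophilic carbonyl carbon (future C4) bonds to the diene terminus next to the gem‑dimethyl carbon (future C5), the allyl‑stabilised neighbouring carbon (future C11) then bonds to the ketene α‑carbon (future C10), closing the cyclobutane and the seven‑membered ring at once with help from the gem‑dimethyl group and the Z‑alkene; C5, C10 and C11 follow from the bridged topology and the E‑alkene (vinyl exo), and the C7 silyloxy group should sit pseudo‑equatorial and anti to the forming C5–C11 bridge, i.e. on the side of the carbonyl bridge.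

Step 9
Reactants: 13 bicyclic cyclobutanone
Product: 15 4-(tert-butyldimethylsilyloxy)-1,5,5-trimethyl-8-vinylbicyclo[4.1.1]oct-2-ene-7-carbaldehyde, via enol ether 14 (not isolated)
Conditions: Ph3P(CH2OMe)Cl, KHMDS, THF, 0 °C → rt; then 0.5 M HCl, THF/H2O, rt
Reagents that add atoms: (methoxymethyl)triphenylphosphonium chloride COC[P+](c1ccccc1)(c1ccccc1)c1ccccc1.[Cl-]; water O
Why: Wittig methoxymethylenation of the strained cyclobutanone (C10 is quaternary and C5 a bridgehead, so enolisation does not compete) followed by acid hydrolysis of enol ether 14 is a one‑carbon homologation to the C4 aldehyde; the configuration at C4 arises on protonation, is epimerisable and is corrected in step 11.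

Step 10
Reactants: 15 vinyl aldehyde
Product: 16 8-acetyl-4-(tert-butyldimethylsilyloxy)-1,5,5-trimethylbicyclo[4.1.1]oct-2-ene-7-carbaldehyde
Conditions: PdCl2 (cat.), CuCl, O2 (1 atm), DMF/H2O (7:1), rt
Reagents that add atoms: water O
Why: Wacker oxidation: Markovnikov oxypalladation of the monosubstituted vinyl group gives the methyl ketone, whereas the ring cis‑alkene, flanked by a quaternary carbon and the silyloxy carbon, is much less reactive; no stereocentre is formed.

Step 11
Reactants: 16 keto aldehyde
Product: 18 7-(tert-butyldimethylsilyloxy)-3-demethyllongipina-2,8-dien-1-one, via β-hydroxy ketone 17 (not isolated)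
Conditions: KOH (0.3 equiv), MeOH, 0 → 40 °C
Reagents that add atoms: none
Why: Base enolises the methyl ketone at C2, the enolate adds to the C3 aldehyde to give β‑hydroxy ketone 17, and E1cB loss of water gives the conjugated C2=C3 enone, which makes the closure irreversible. The closest known reaction type is the intramolecular aldol condensation of a 1,5‑keto aldehyde to a cyclohex‑2‑enone (the ring‑closing half of a Robinson annulation). The ring C1–C2–C3–C4–C5–C11 closes in the 6‑(enolendo)‑exo‑trig mode; the seven‑membered bridge locks the cyclobutane pucker so that the exo groups at C4 and C11 are syn‑diaxial and within bonding distance. No stereocentre is created in the product (the carbinol centre of 17 is lost), but C4 and C11 are each α to a carbonyl group and epimerise under the conditions, so any trans material is funnelled through the one isomer that can cyclise. The step needs the ketone‑enolate/aldehyde‑acceptor pairing: the reverse pairing (C4 enolate onto C1) would give a bicyclo[1.1.1]pentane, enolisation of C1 towards C11 closes no ring, and the silyl ether, the ring alkene and the quaternary C10 carry no acidic hydrogen.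

Step 12
Reactants: 18 tricyclic dienone
Product: 19 7-(tert-butyldimethylsilyloxy)longipin-8-en-1-one
Conditions: Me2CuLi, Et2O, −78 → −30 °C; then aq. NH4Cl
Reagents that add atoms: lithium dimethylcuprate [Li+].C[Cu-]C
Why: Conjugate addition of the cuprate to the enone: the methyl group enters C3 from the face of the C5–H bridge, anti to the methyl‑bearing C10 bridge, as nucleophiles do with bicyclo[3.1.1]hept‑3‑en‑2‑ones, which sets C3; the isolated C8=C9 alkene does not react.

Step 13
Reactants: 19 tricyclic alkenyl ketone
Product: 20 7-(tert-butyldimethylsilyloxy)-8,9-dihydroxylongipinan-1-one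
Conditions: OsO4 (5 mol %), NMO (2 equiv), acetone/H2O (5:1), rt
Reagents that add atoms: osmium tetroxide O=[Os](=O)(=O)=O; N-methylmorpholine N-oxide C[N+]1([O-])CCOCC1; water O
Why: Osmium‑catalysed syn‑dihydroxylation of the C8=C9 alkene on the face anti to the bulky allylic C7 silyloxy group (and anti to the C4 bridge) gives the 8,9‑cis diol trans to O7, setting C8 and C9.

Step 14
Reactants: 20 silyloxy diol
Product: 21 7,8,9-trihydroxylongipinan-1-one
Conditions: HF·pyridine, THF, 0 °C → rt
Reagents that add atoms: none
Why: Fluoride cleaves the Si–O bond (strong Si–F bond) under weakly acidic conditions that leave the ketone and the triol untouched.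

Step 15
Reactants: 21 triol; 22 angelic acid
Product: 25 7,8,9-tris(angeloyloxy)longipinan-1-one (CNP0138097.1), via 8-monoangelate 23 (not isolated), via 7,8-diangelate 24 (not isolated)
Conditions: 22 (9 equiv), 2,4,6‑trichlorobenzoyl chloride (9 equiv), Et3N (10 equiv), toluene, rt (forms the mixed anhydride); then 21, toluene, 80 °C until the mono‑ and diesters are consumed, no DMAP
Reagents that add atoms: angelic 2,4,6-trichlorobenzoic anhydride C/C=C(/C)C(=O)OC(=O)c1c(Cl)cc(Cl)cc1Cl
Why: Yamaguchi‑type esterification with the mixed anhydride preformed from 22, run without a nucleophilic catalyst: three successive acyl transfers, each consuming one equivalent of the mixed anhydride at its less hindered angeloyl carbonyl, esterify first the C8 hydroxyl (the only one that is not neopentylic, giving 23), then the C7 hydroxyl (24) and last the C9 hydroxyl, and the absence of DMAP avoids Z to E isomerisation to tiglate; no stereocentre changes.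

**Compound list**

1 | methyl sorbate, methyl (2E,4E)-hexa-2,4-dienoate | COC(=O)/C=C/C=C/C | starting material
2 | methyl 2-methylhexa-3,5-dienoate (racemic, not isolated) | COC(=O)C(C)/C=C/C=C | intermediate
3 | methyl (E)-2,2-dimethylhexa-3,5-dienoate | COC(=O)C(C)(C)/C=C/C=C | intermediate
4 | (E)-2,2-dimethylhexa-3,5-dien-1-ol | OCC(C)(C)/C=C/C=C | intermediate
5 | (E)-2,2-dimethylhexa-3,5-dienal | O=CC(C)(C)/C=C/C=C | intermediate
6 | methyl tiglate, methyl (E)-2-methylbut-2-enoate | COC(=O)/C(C)=C/C | starting material
7 | tert-butyl[(1-methoxy-2-methylbuta-1,3-dien-1-yl)oxy]dimethylsilane (E/Z mixture) | COC(O[Si](C)(C)C(C)(C)C)=C(C)C=C | intermediate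
8 | methyl (2E,5R,7E)-5-hydroxy-2,6,6-trimethyldeca-2,7,9-trienoate | COC(=O)/C(C)=C/C[C@@H](O)C(C)(C)/C=C/C=C | intermediate
9 | methyl (2E,5R,7E)-5-(tert-butyldimethylsilyloxy)-2,6,6-trimethyldeca-2,7,9-trienoate | COC(=O)/C(C)=C/C[C@@H](O[Si](C)(C)C(C)(C)C)C(C)(C)/C=C/C=C | intermediate
10 | (2E,5R,7E)-5-(tert-butyldimethylsilyloxy)-2,6,6-trimethyldeca-2,7,9-trienoic acid | OC(=O)/C(C)=C/C[C@@H](O[Si](C)(C)C(C)(C)C)C(C)(C)/C=C/C=C | intermediate
11 | acid chloride of 10 (not isolated) | ClC(=O)/C(C)=C/C[C@@H](O[Si](C)(C)C(C)(C)C)C(C)(C)/C=C/C=C | intermediate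
12 | (3Z,5R,7E)-5-(tert-butyldimethylsilyloxy)-2,6,6-trimethyldeca-1,3,7,9-tetraen-1-one, the vinylketene (not isolated) | O=C=C(C)/C=C\[C@@H](O[Si](C)(C)C(C)(C)C)C(C)(C)/C=C/C=C | intermediate
13 | 4-(tert-butyldimethylsilyloxy)-1,5,5-trimethyl-8-vinylbicyclo[4.1.1]oct-2-en-7-one; silyloxy on the side of the C7 carbonyl bridge, vinyl anti to the four‑carbon bridge | C1[C@@H](O[Si](C)(C)C(C)(C)C)C(C)(C)[C@H]2C(=O)[C@@](C)(C=1)[C@@H]2C=C | intermediate
14 | 7-(methoxymethylene) enol ether of 13 (E/Z mixture, not isolated) | C1[C@@H](O[Si](C)(C)C(C)(C)C)C(C)(C)[C@H]2C(=COC)[C@@](C)(C=1)[C@@H]2C=C | intermediate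
15 | 4-(tert-butyldimethylsilyloxy)-1,5,5-trimethyl-8-vinylbicyclo[4.1.1]oct-2-ene-7-carbaldehyde; formyl and vinyl cis, both anti to the four‑carbon bridge (epimer that cyclises shown) | C1[C@@H](O[Si](C)(C)C(C)(C)C)C(C)(C)[C@H]2[C@H](C=O)[C@@](C)(C=1)[C@@H]2C=C | intermediate
16 | 8-acetyl-4-(tert-butyldimethylsilyloxy)-1,5,5-trimethylbicyclo[4.1.1]oct-2-ene-7-carbaldehyde; acetyl and formyl cis, both anti to the four‑carbon bridge | C1[C@@H](O[Si](C)(C)C(C)(C)C)C(C)(C)[C@H]2[C@H](C=O)[C@@](C)(C=1)[C@@H]2C(C)=O | intermediate
17 | 7-(tert-butyldimethylsilyloxy)-3-hydroxy-3-demethyllongipin-8-en-1-one, the aldol (C3 configuration open, not isolated) | C1[C@@H](O[Si](C)(C)C(C)(C)C)C(C)(C)[C@H]2[C@@H]3C(O)CC(=O)[C@H]2[C@]3(C)C=1 | intermediate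
18 | 7-(tert-butyldimethylsilyloxy)-3-demethyllongipina-2,8-dien-1-one (no methyl at C3) | C1[C@@H](O[Si](C)(C)C(C)(C)C)C(C)(C)[C@H]2[C@@H]3C=CC(=O)[C@H]2[C@]3(C)C=1 | intermediate
19 | 7-(tert-butyldimethylsilyloxy)longipin-8-en-1-one; C3 methyl anti to the C10 bridge | C1[C@@H](O[Si](C)(C)C(C)(C)C)C(C)(C)[C@H]2[C@@H]3[C@H](C)CC(=O)[C@H]2[C@]3(C)C=1 | intermediate
20 | 7-(tert-butyldimethylsilyloxy)-8,9-dihydroxylongipinan-1-one; 8,9‑cis diol trans to O7 | O[C@@H]1[C@@H](O[Si](C)(C)C(C)(C)C)C(C)(C)[C@H]2[C@@H]3[C@H](C)CC(=O)[C@H]2[C@]3(C)[C@@H]1O | intermediate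
21 | 7,8,9-trihydroxylongipinan-1-one; 8‑OH and 9‑OH cis, 7‑OH trans to both | O[C@@H]1[C@@H](O)C(C)(C)[C@H]2[C@@H]3[C@H](C)CC(=O)[C@H]2[C@]3(C)[C@@H]1O | intermediate
22 | angelic acid, (Z)-2-methylbut-2-enoic acid | C/C=C(/C)C(=O)O | starting material
23 | 8-(angeloyloxy)-7,9-dihydroxylongipinan-1-one, the 8-monoangelate (not isolated) | C/C=C(/C)C(=O)O[C@@H]1[C@@H](O)C(C)(C)[C@H]2[C@@H]3[C@H](C)CC(=O)[C@H]2[C@]3(C)[C@@H]1O | intermediate
24 | 7,8-bis(angeloyloxy)-9-hydroxylongipinan-1-one, the 7,8-diangelate (not isolated) | C/C=C(/C)C(=O)O[C@@H]1[C@@H](OC(=O)/C(C)=C\C)C(C)(C)[C@H]2[C@@H]3[C@H](C)CC(=O)[C@H]2[C@]3(C)[C@@H]1O | intermediate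
25 | 7,8,9-tris(angeloyloxy)longipinan-1-one (CNP0138097.1) | C/C=C(/C)C(=O)O[C@@H]1[C@@H](OC(=O)/C(C)=C\C)C(C)(C)[C@H]2[C@@H]3[C@H](C)CC(=O)[C@H]2[C@]3(C)[C@@H]1OC(=O)/C(C)=C\C | target

**Summary**

Total step count: 15. Longest linear sequence: 14 steps (1–3, then 5–15, from methyl sorbate); step 4 is a one‑step branch.

**Steps most likely to fail**

Step 8. The cycloaddition may take the other facial course, with the C7 silyloxy group ending on the side of the vinyl‑bearing bridge, because the single remote stereocentre controls the approach only through the conformation of the forming seven‑membered ring. The fallback sets out from acid 10 and uses the two one‑carbon bridges as interchangeable handles. The same cycloaddition then gives the diastereomeric cycloadduct F1. A Wittig reaction with (1‑methoxyethylidene)triphenylphosphorane converts its cyclobutanone into the 1‑methoxyethylidene enol ether F2, and acid hydrolysis gives the acetyl vinyl compound F3, whose acetyl group now sits at C11. Lemieux–Johnson cleavage (OsO4 cat., NaIO4, 2,6‑lutidine) of the terminal vinyl group, which reacts ahead of the hindered ring alkene, gives the C4 aldehyde and so returns to the route at keto aldehyde 16.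

Step 11. The aldol addition may revert (retro‑aldol of the strained β‑hydroxy ketone) faster than it dehydrates, so that intermolecular condensation of the aldehyde takes over. The fallback sets out from aldehyde 15 and replaces the reversible addition by a kinetically controlled one. The aldehyde is converted with HC(OMe)3/PPTS into the dimethyl acetal F4, and Wacker oxidation gives the acetal methyl ketone F5. Kinetic enolisation and silylation (LDA, TMSCl, −78 °C) give the terminal silyl enol ether F6. TiCl4 at −78 °C then triggers an intramolecular Mukaiyama aldol addition to the oxocarbenium ion, giving the tricyclic β‑methoxy ketone F7. DBU eliminates methanol, and the route is rejoined at enone 18.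

Step 15. Part of the angeloyl groups may isomerise from Z to E during the slow acylation of the neopentylic C7 and C9 hydroxyls, and the acylation may stop at the partial esters. The fallback sets out from triol 21 and builds the Z double bonds on the molecule instead of carrying them in. The triol is esterified (DCC, DMAP) with the unhindered, saturated 2‑[bis(2,2,2‑trifluoroethoxy)phosphoryl]propanoic acid to the tris(phosphonopropionate) F8. A threefold Z‑selective Still–Gennari olefination with acetaldehyde (KHMDS, 18‑crown‑6, THF, −78 °C) then gives the three angelates and arrives at target 25.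

**Further compounds**

F1 | step 8 | 4-(tert-butyldimethylsilyloxy)-1,5,5-trimethyl-8-vinylbicyclo[4.1.1]oct-2-en-7-one, diastereomer with the silyloxy group on the side of the vinyl‑bearing bridge | C1[C@@H](O[Si](C)(C)C(C)(C)C)C(C)(C)[C@H]2[C@H](C=C)[C@@](C)(C=1)C2=O
F2 | step 8 | 7-(1-methoxyethylidene) enol ether of F1 (E/Z mixture) | C1[C@@H](O[Si](C)(C)C(C)(C)C)C(C)(C)[C@H]2[C@H](C=C)[C@@](C)(C=1)C2=C(C)OC
F3 | step 8 | 7-acetyl-4-(tert-butyldimethylsilyloxy)-1,5,5-trimethyl-8-vinylbicyclo[4.1.1]oct-2-ene (acetyl at the future C11, vinyl at the future C4) | C1[C@@H](O[Si](C)(C)C(C)(C)C)C(C)(C)[C@H]2[C@H](C=C)[C@@](C)(C=1)[C@@H]2C(C)=O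
F4 | step 11 | dimethyl acetal of 15 | C1[C@@H](O[Si](C)(C)C(C)(C)C)C(C)(C)[C@H]2[C@H](C(OC)OC)[C@@](C)(C=1)[C@@H]2C=C
F5 | step 11 | 8-acetyl-7-(dimethoxymethyl)-4-(tert-butyldimethylsilyloxy)-1,5,5-trimethylbicyclo[4.1.1]oct-2-ene | C1[C@@H](O[Si](C)(C)C(C)(C)C)C(C)(C)[C@H]2[C@H](C(OC)OC)[C@@](C)(C=1)[C@@H]2C(C)=O
F6 | step 11 | terminal trimethylsilyl enol ether of F5 | C1[C@@H](O[Si](C)(C)C(C)(C)C)C(C)(C)[C@H]2[C@H](C(OC)OC)[C@@](C)(C=1)[C@@H]2C(=C)O[Si](C)(C)C
F7 | step 11 | 7-(tert-butyldimethylsilyloxy)-3-methoxy-3-demethyllongipin-8-en-1-one (C3 configuration open) | C1[C@@H](O[Si](C)(C)C(C)(C)C)C(C)(C)[C@H]2[C@@H]3C(OC)CC(=O)[C@H]2[C@]3(C)C=1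
F8 | step 15 | 7,8,9-tris{2-[bis(2,2,2-trifluoroethoxy)phosphoryl]propanoyloxy}longipinan-1-one | CC(P(=O)(OCC(F)(F)F)OCC(F)(F)F)C(=O)O[C@@H]1[C@@H](OC(=O)C(C)P(=O)(OCC(F)(F)F)OCC(F)(F)F)C(C)(C)[C@H]2[C@@H]3[C@H](C)CC(=O)[C@H]2[C@]3(C)[C@@H]1OC(=O)C(C)P(=O)(OCC(F)(F)F)OCC(F)(F)F
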